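Ring D, the methyl-bearing benzene ring, alternates three C–OH carbons with the carbons that carry the methyl group, the CH2 link to ring C and the butanoyl group: the folding pattern of a 2-methyl-4-(arylmethyl)-3,5,7-trioxodecanoate. Two ring D bonds are therefore disconnected, so that the ring comes from methyl 2-methyl-3-oxo-5-(2,4,6-trimethoxyphenyl)pentanoate, whose aryl group is the masked ring C, and methyl 3-oxohexanoate. In one operation the dianion of the former is acylated at C4 by the latter and the resulting triketo ester closes by Claisen condensation, giving ring D with the C–D bridge already in place. Acylation, demethylation and two Mannich bridgings then complete rings C, B and A.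

Key step: step 4

Remark: rings are lettered A (gem-dimethyl trione enol) to D (methylated arene) along the chain; the target has no stereocentre, and 3 to 8 are used as racemates or stereoisomer mixtures whose centres are lost by step 4.

Step 1
Reactants: 1 methyl 2-methyl-3-oxobutanoate (racemic); 2 2,4,6-trimethoxybenzaldehyde
Product: 3 methyl 5-hydroxy-2-methyl-3-oxo-5-(2,4,6-trimethoxyphenyl)pentanoate (mixture of racemic diastereomers)
Conditions: LiN(i-Pr)2 (2.2 equiv), THF, −78 to 0 °C; 2, −78 °C; AcOH, −78 °C
Reagents that add atoms: none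
Why: The dianion of the β-keto ester should add through its terminal, more basic carbon to the non-enolisable aldehyde (γ-selective aldol addition), and the cold acetic acid quench avoids retro-aldol and lactonisation; the carbinol centre forms without control and is removed in step 2.

Step 2
Reactants: 3 methyl 5-hydroxy-2-methyl-3-oxo-5-(2,4,6-trimethoxyphenyl)pentanoate
Product: 5 methyl (4E)-2-methyl-3-oxo-5-(2,4,6-trimethoxyphenyl)pent-4-enoate (racemic), via benzylic mesylate 4 (not isolated)
Conditions: MsCl (1.3 equiv), Et3N (3 equiv), CH2Cl2, 0 °C to rt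
Reagents that add atoms: none
Why: Sulfonylation of the strongly activated benzylic alcohol and base-induced β-elimination (aldol dehydration under basic conditions, so that no acid-induced lactonisation can occur) should give the conjugated enone as the more stable E isomer.

Step 3
Reactants: 5 methyl (4E)-2-methyl-3-oxo-5-(2,4,6-trimethoxyphenyl)pent-4-enoate
Product: 6 methyl 2-methyl-3-oxo-5-(2,4,6-trimethoxyphenyl)pentanoate (racemic)
Conditions: H2 (1 atm), 10% Pd/C, EtOAc, rt
Reagents that add atoms: none
Why: Catalytic hydrogenation should saturate the conjugated C=C and leave the ketone, the ester and the aryl methyl ethers untouched.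

Step 4
Reactants: 6 methyl 2-methyl-3-oxo-5-(2,4,6-trimethoxyphenyl)pentanoate; 7 methyl 3-oxohexanoate
Product: 9 1-{2,4,6-trihydroxy-3-methyl-5-[(2,4,6-trimethoxyphenyl)methyl]phenyl}butan-1-one, via triketo ester 8 (not isolated)
Conditions: 6, LiN(i-Pr)2 (2.05 equiv), THF, −78 to 0 °C; Na enolate of 7 (1.5 equiv; NaH, THF, 0 °C), −78 °C to rt; then NaOMe, MeOH, rt, N2; cold 2 M HCl
Reagents that add atoms: none
Why: The dianion of 6 (enolate at C2, carbanion at C4) should add through C4 to the ester carbonyl of the sodium enolate of 7, the expelled methoxide deprotonates the new diketone, and in methanolic methoxide the carbon between the two new ketones (C6 of 8) attacks the methyl ester C1, expels a second methoxide and the cyclic trione tautomerises to the phenol. The closest known reaction type is the terminal acylation of β-keto ester dianions by β-keto ester enolate salts to 3,5,7-triketo esters, followed by base-induced Claisen cyclisation of such esters to acylphloroglucinols. Ring D closes by a 6-(enolendo)-exo-trig acyl substitution. No stereocentre is created, and the racemic C2 centre of 6 disappears on aromatisation. The step needs crossed instead of self-condensation, attack through C4 instead of C2, and Claisen instead of aldol or lactone folding: 6 has a single α' position and only two equivalents of amide base are present, so that 7 stays a monoanion with the less hindered ester; C4 is the more basic carbon of the dianion; and the C2 methyl group makes the C2-to-C7 aldol adduct a quaternary, non-aromatisable and therefore reversible product, while the strong base keeps every ketone enolised and leaves the ester as the only electrophile.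

Step 5
Reactants: 9 1-{2,4,6-trihydroxy-3-methyl-5-[(2,4,6-trimethoxyphenyl)methyl]phenyl}butan-1-one; 10 butanoyl chloride
Product: 11 1-{3-[(3-butanoyl-2,4,6-trimethoxyphenyl)methyl]-2,4,6-trihydroxy-5-methylphenyl}butan-1-one
Conditions: 10 (1.2 equiv), AlCl3 (5 equiv), CH2Cl2/MeNO2, −10 to 0 °C; ice-cold 1 M HCl
Reagents that add atoms: none
Why: Friedel–Crafts acylation should occur at one of the two equivalent free carbons of the trimethoxy ring (ring D has none), the first acyl group deactivates the ring against a second, and the ring D phenols are held as aluminium phenoxides, so that any aryl butanoate returns its acyl group by Fries-type transfer.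

Step 6
Reactants: 11 1-{3-[(3-butanoyl-2,4,6-trimethoxyphenyl)methyl]-2,4,6-trihydroxy-5-methylphenyl}butan-1-one
Product: 12 1-{3-[(3-butanoyl-2,4,6-trihydroxyphenyl)methyl]-2,4,6-trihydroxy-5-methylphenyl}butan-1-one
Conditions: BBr3 (8 equiv), CH2Cl2, −78 °C to rt; MeOH, then H2O
Reagents that add atoms: none
Why: Lewis acid cleavage of aryl methyl ethers (BBr3 demethylation) should remove all three methyl groups, and because both rings now carry an acyl group their lowered basicity protects the diarylmethane bridge against ipso-protonation.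

Step 7
Reactants: 12 1-{3-[(3-butanoyl-2,4,6-trihydroxyphenyl)methyl]-2,4,6-trihydroxy-5-methylphenyl}butan-1-one
Product: 13 1-{3-({3-butanoyl-5-[(dimethylamino)methyl]-2,4,6-trihydroxyphenyl}methyl)-2,4,6-trihydroxy-5-methylphenyl}butan-1-one
Conditions: [CH2=NMe2]I (1.05 equiv), Et3N (1.1 equiv), MeCN, 0 °C to rt
Reagents that add atoms: N,N-dimethylmethyleneiminium iodide, C=[N+](C)C.[I-]
Why: Mannich aminomethylation can only go to the single remaining aromatic C–H, on ring C, and the preformed iminium salt avoids free formaldehyde and with it symmetrical methylene-bis by-products.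

Step 8
Reactants: 14 benzene-1,3,5-triol (phloroglucinol); 10 butanoyl chloride
Product: 15 1-(2,4,6-trihydroxyphenyl)butan-1-one
Conditions: 10 (1.0 equiv), AlCl3 (3.5 equiv), PhNO2/CH2Cl2, 0 °C to rt; 1 M HCl
Reagents that add atoms: none
Why: Friedel–Crafts C-acylation of phloroglucinol should stop after one acyl group because the hydrogen-bonded ketone deactivates the ring.

Step 9
Reactants: 13 1-{3-({3-butanoyl-5-[(dimethylamino)methyl]-2,4,6-trihydroxyphenyl}methyl)-2,4,6-trihydroxy-5-methylphenyl}butan-1-one; 15 1-(2,4,6-trihydroxyphenyl)butan-1-one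
Product: 16 1-{3-[(3-butanoyl-2,4,6-trihydroxyphenyl)methyl]-5-[(3-butanoyl-2,4,6-trihydroxy-5-methylphenyl)methyl]-2,4,6-trihydroxyphenyl}butan-1-one (rings B–C–D, one free carbon left on ring B)
Conditions: 15 (5 equiv), 1,4-dioxane, 80 °C, N2; dilute HCl wash
Reagents that add atoms: none
Why: Thermal loss of dimethylamine from the phenolic Mannich base should give an ortho-quinone methide on ring C that is captured at a ring carbon of 15 (Michael-type C-alkylation of a phenol), and the large excess of 15, whose two free carbons are equivalent, holds the reaction at mono-alkylation.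

Step 10
Reactants: 15 1-(2,4,6-trihydroxyphenyl)butan-1-one
Product: 17 2-butanoyl-3,5-dihydroxy-4,4-dimethylcyclohexa-2,5-dien-1-one (butyrylfilicinic acid)
Conditions: NaOMe (3.5 equiv), MeI (2.5 equiv), MeOH, 0 °C to rt; HCl work-up, chromatography
Reagents that add atoms: iodomethane, CI
Why: Twofold C-methylation of the phloroglucinolate at one ring carbon (dearomatising alkylation with methoxide and iodomethane) should give the gem-dimethyl trione enol, to be separated from under- and over-methylated congeners.

Step 11
Reactants: 17 2-butanoyl-3,5-dihydroxy-4,4-dimethylcyclohexa-2,5-dien-1-one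
Product: 18 2-butanoyl-6-[(dimethylamino)methyl]-3,5-dihydroxy-4,4-dimethylcyclohexa-2,5-dien-1-one hydroiodide
Conditions: [CH2=NMe2]I (1.05 equiv), MeCN, 0 °C to rt; precipitation with Et2O
Reagents that add atoms: N,N-dimethylmethyleneiminium iodide, C=[N+](C)C.[I-]
Why: The enolised cyclic β-triketone attacks the iminium ion through its only C–H carbon, C6 (Mannich reaction), and keeping the product as its ammonium salt without base blocks amine loss and self-condensation to the methylene-bis compound.

Step 12
Reactants: 16 1-{3-[(3-butanoyl-2,4,6-trihydroxyphenyl)methyl]-5-[(3-butanoyl-2,4,6-trihydroxy-5-methylphenyl)methyl]-2,4,6-trihydroxyphenyl}butan-1-one; 18 2-butanoyl-6-[(dimethylamino)methyl]-3,5-dihydroxy-4,4-dimethylcyclohexa-2,5-dien-1-one hydroiodide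
Product: 19 2-butanoyl-6-{[3-butanoyl-5-({3-butanoyl-5-[(3-butanoyl-2,4,6-trihydroxy-5-methylphenyl)methyl]-2,4,6-trihydroxyphenyl}methyl)-2,4,6-trihydroxyphenyl]methyl}-3,5-dihydroxy-4,4-dimethylcyclohexa-2,5-dien-1-one (CNP0246352.0)
Conditions: 18 (1.3 equiv), NaOAc (3 equiv), THF/EtOH, 20 to 40 °C, N2; 0.5 M HCl wash
Reagents that add atoms: none
Why: Acetate frees the Mannich base, which should lose dimethylamine near room temperature to a 2-methylene-1,3-dione that is trapped by the one free ring B carbon of 16 (Michael-type C-alkylation), and forming the most labile bridge, between ring A and ring B, last and under mild conditions limits exchange of ring units.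

Compound list
1 | methyl 2-methyl-3-oxobutanoate (racemic) | COC(=O)C(C)C(C)=O | starting material
2 | 2,4,6-trimethoxybenzaldehyde | COc1cc(OC)c(C=O)c(OC)c1 | starting material
3 | methyl 5-hydroxy-2-methyl-3-oxo-5-(2,4,6-trimethoxyphenyl)pentanoate (mixture of racemic diastereomers) | COC(=O)C(C)C(=O)CC(O)c1c(OC)cc(OC)cc1OC | intermediate
4 | methyl 5-(methanesulfonyloxy)-2-methyl-3-oxo-5-(2,4,6-trimethoxyphenyl)pentanoate (mixture of racemic diastereomers, not isolated) | COC(=O)C(C)C(=O)CC(OS(C)(=O)=O)c1c(OC)cc(OC)cc1OC | intermediate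
5 | methyl (4E)-2-methyl-3-oxo-5-(2,4,6-trimethoxyphenyl)pent-4-enoate (racemic) | COC(=O)C(C)C(=O)/C=C/c1c(OC)cc(OC)cc1OC | intermediate
6 | methyl 2-methyl-3-oxo-5-(2,4,6-trimethoxyphenyl)pentanoate (racemic) | COC(=O)C(C)C(=O)CCc1c(OC)cc(OC)cc1OC | intermediate
7 | methyl 3-oxohexanoate | CCCC(=O)CC(=O)OC | starting material
8 | methyl 2-methyl-3,5,7-trioxo-4-[(2,4,6-trimethoxyphenyl)methyl]decanoate (present as its polyenolate, stereoisomer mixture, not isolated) | COC(=O)C(C)C(=O)C(Cc1c(OC)cc(OC)cc1OC)C(=O)CC(=O)CCC | intermediate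
9 | 1-{2,4,6-trihydroxy-3-methyl-5-[(2,4,6-trimethoxyphenyl)methyl]phenyl}butan-1-one | CCCC(=O)c1c(O)c(C)c(O)c(Cc2c(OC)cc(OC)cc2OC)c1O | intermediate
10 | butanoyl chloride | CCCC(=O)Cl | starting material
11 | 1-{3-[(3-butanoyl-2,4,6-trimethoxyphenyl)methyl]-2,4,6-trihydroxy-5-methylphenyl}butan-1-one | CCCC(=O)c1c(O)c(C)c(O)c(Cc2c(OC)cc(OC)c(C(=O)CCC)c2OC)c1O | intermediate
12 | 1-{3-[(3-butanoyl-2,4,6-trihydroxyphenyl)methyl]-2,4,6-trihydroxy-5-methylphenyl}butan-1-one | CCCC(=O)c1c(O)c(C)c(O)c(Cc2c(O)cc(O)c(C(=O)CCC)c2O)c1O | intermediate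
13 | 1-{3-({3-butanoyl-5-[(dimethylamino)methyl]-2,4,6-trihydroxyphenyl}methyl)-2,4,6-trihydroxy-5-methylphenyl}butan-1-one | CCCC(=O)c1c(O)c(C)c(O)c(Cc2c(O)c(CN(C)C)c(O)c(C(=O)CCC)c2O)c1O | intermediate
14 | benzene-1,3,5-triol (phloroglucinol) | Oc1cc(O)cc(O)c1 | starting material
15 | 1-(2,4,6-trihydroxyphenyl)butan-1-one | CCCC(=O)c1c(O)cc(O)cc1O | intermediate
16 | 1-{3-[(3-butanoyl-2,4,6-trihydroxyphenyl)methyl]-5-[(3-butanoyl-2,4,6-trihydroxy-5-methylphenyl)methyl]-2,4,6-trihydroxyphenyl}butan-1-one | CCCC(=O)c1c(O)c(C)c(O)c(Cc2c(O)c(Cc3c(O)cc(O)c(C(=O)CCC)c3O)c(O)c(C(=O)CCC)c2O)c1O | intermediate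
17 | 2-butanoyl-3,5-dihydroxy-4,4-dimethylcyclohexa-2,5-dien-1-one | CCCC(=O)C1=C(O)C(C)(C)C(O)=CC1=O | intermediate
18 | 2-butanoyl-6-[(dimethylamino)methyl]-3,5-dihydroxy-4,4-dimethylcyclohexa-2,5-dien-1-one hydroiodide | CCCC(=O)C1=C(O)C(C)(C)C(O)=C(C[NH+](C)C)C1=O.[I-] | intermediate
19 | 2-butanoyl-6-{[3-butanoyl-5-({3-butanoyl-5-[(3-butanoyl-2,4,6-trihydroxy-5-methylphenyl)methyl]-2,4,6-trihydroxyphenyl}methyl)-2,4,6-trihydroxyphenyl]methyl}-3,5-dihydroxy-4,4-dimethylcyclohexa-2,5-dien-1-one (CNP0246352.0) | CCCC(=O)C1=C(O)C(C)(C)C(O)=C(Cc2c(O)c(Cc3c(O)c(Cc4c(O)c(C)c(O)c(C(=O)CCC)c4O)c(O)c(C(=O)CCC)c3O)c(O)c(C(=O)CCC)c2O)C1=O | target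

Total step count: 12. Longest linear sequence: 9 steps (steps 1, 2, 3, 4, 5, 6, 7, 9 and 12).

Steps most likely to fail, in this order: step 4, step 5, step 12.

Step 4. Proton exchange between the dianion of 6 and the enolate of 7 may occur, since both are β-keto ester anions with a secondary α' carbon. It would return 6 as its unreactive monoanion and let 7 condense with itself. The hindered secondary carbanion may also add too slowly, and the triketo ester may fold through oxygen to a 2-pyranone. The fallback gives up the chain folding for conventional arene chemistry; it sets out from 10 and 15, comes back at 12 and replaces steps 1 to 6. Commercial 2-methylbenzene-1,3,5-triol F1 is C-acylated with 10 (AlCl3, PhNO2/CH2Cl2) to 1-(2,4,6-trihydroxy-3-methylphenyl)butan-1-one F2. Its single free ring carbon is aminomethylated ([CH2=NMe2]I, Et3N, MeCN) to 1-{3-[(dimethylamino)methyl]-2,4,6-trihydroxy-5-methylphenyl}butan-1-one F3. Heating F3 with an excess of 15 in 1,4-dioxane should give 12 by the same quinone methide alkylation as in step 9.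

Step 5. The ring D phenols may be O-acylated, and the acidic medium may protonate the still unacylated, very electron-rich ring C at its substituted carbon, with loss or migration of the benzylic bridge. The fallback sets out from 9 and comes back at 12. Ring D is capped first by exhaustive O-methylation (Me2SO4, K2CO3, acetone, reflux) to 1-{2,4,6-trimethoxy-3-methyl-5-[(2,4,6-trimethoxyphenyl)methyl]phenyl}butan-1-one F4. Ring C is then acylated without metal halide and without free phenol, by the mixed anhydride of butanoic acid and trifluoroacetic anhydride, to 1-{3-[(3-butanoyl-2,4,6-trimethoxyphenyl)methyl]-2,4,6-trimethoxy-5-methylphenyl}butan-1-one F5. BBr3 in CH2Cl2 then removes all six methyl groups and should give 12.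

Step 12. The methylene bridges may open by retro-Michael reaction and re-add, which exchanges ring units, and the liberated ring A Mannich base may condense with itself to the symmetrical methylene-bis(trione). The fallback exchanges the roles of the partners; it sets out from 16 and 17 and comes back at 19. Compound 16 is aminomethylated at its one free ring B carbon ([CH2=NMe2]I, Et3N, MeCN) to 1-{3-({3-butanoyl-5-[(dimethylamino)methyl]-2,4,6-trihydroxyphenyl}methyl)-5-[(3-butanoyl-2,4,6-trihydroxy-5-methylphenyl)methyl]-2,4,6-trihydroxyphenyl}butan-1-one F6. Warming F6 in 1,4-dioxane with an excess of 17, a strong carbon nucleophile that captures the ring B quinone methide, should give 19.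

Further compounds
F1 | step 4 | 2-methylbenzene-1,3,5-triol (bought) | Cc1c(O)cc(O)cc1O
F2 | step 4 | 1-(2,4,6-trihydroxy-3-methylphenyl)butan-1-one | CCCC(=O)c1c(O)cc(O)c(C)c1O
F3 | step 4 | 1-{3-[(dimethylamino)methyl]-2,4,6-trihydroxy-5-methylphenyl}butan-1-one | CCCC(=O)c1c(O)c(C)c(O)c(CN(C)C)c1O
F4 | step 5 | 1-{2,4,6-trimethoxy-3-methyl-5-[(2,4,6-trimethoxyphenyl)methyl]phenyl}butan-1-one | CCCC(=O)c1c(OC)c(C)c(OC)c(Cc2c(OC)cc(OC)cc2OC)c1OC
F5 | step 5 | 1-{3-[(3-butanoyl-2,4,6-trimethoxyphenyl)methyl]-2,4,6-trimethoxy-5-methylphenyl}butan-1-one | CCCC(=O)c1c(OC)c(C)c(OC)c(Cc2c(OC)cc(OC)c(C(=O)CCC)c2OC)c1OC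
F6 | step 12 | 1-{3-({3-butanoyl-5-[(dimethylamino)methyl]-2,4,6-trihydroxyphenyl}methyl)-5-[(3-butanoyl-2,4,6-trihydroxy-5-methylphenyl)methyl]-2,4,6-trihydroxyphenyl}butan-1-one | CCCC(=O)c1c(O)c(C)c(O)c(Cc2c(O)c(Cc3c(O)c(CN(C)C)c(O)c(C(=O)CCC)c3O)c(O)c(C(=O)CCC)c2O)c1O
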